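A direct plan would condense 5-benzyloxy-2-hydroxy-3,4,6-trimethoxyacetophenone (A1) with 2-benzyloxy-6-methoxybenzaldehyde (A2) to the 2'-hydroxychalcone A3, would close ring C oxidatively, and would end with debenzylation to the tetramethoxyflavone diol A4 and cleavage of its 5-methyl ether.
Its weakest steps would be:
- the para-hydroxylation of a tetraoxygenated phenol needed to reach A1 (persulfate oxidation): such electron-rich phenols would give low conversion and over-oxidised material;
- the aldol condensation of A1 with A2: a hexasubstituted ketone and a di-ortho-substituted aldehyde would react slowly and reversibly, with retro-aldol and Cannizzaro losses;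
- the final cleavage of one methyl ether out of four in A4: only chelation to the C4 carbonyl would single out 5-OMe, so over-demethylation would be hard to exclude.

The route disconnects ring A itself. The contiguous carbons C6, C7, C8 and C8a with their oxygens (OH, OMe, OMe, O1) are the four carbons of dimethyl squarate; C5 and C4a are the alkene carbons of a β-benzyloxyacrylamide whose amide carbon becomes C4. A thermal Moore ring expansion of their adduct (4π opening, 6π closure) builds the hexasubstituted ring A in one operation with 6-OH free, 7,8-OMe in place and the 5-oxygen already differentiated. Ring C is then closed from an ynone onto the only free ortho phenol. Thus no arene hydroxylation, no hindered aldol condensation and no selective demethylation occurs.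

Key step: step 5

Remark: atom labels C2–C8a refer to the flavone numbering of the target; compounds 11 and 16 are electron-rich hydroquinones and are assumed to be handled under argon with degassed solvents.

Step 1
Reactants: 1 propiolic acid
Product: 2 N-methoxy-N-methylprop-2-ynamide
Conditions: MeNHOMe·HCl (1.1 equiv), N-methylmorpholine (1.1 equiv), N,N'-dicyclohexylcarbodiimide (1.05 equiv), CH2Cl2, −10 → 0 °C, 3 h
Reagents that add atoms: N,O-dimethylhydroxylamine hydrochloride, CNOC.Cl
Why: Carbodiimide amide coupling, in which the O-acylisourea of the acid should be aminolysed at low temperature faster than the weakly nucleophilic hydroxylamine can add to the triple bond.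

Step 2
Reactants: 2 N-methoxy-N-methylprop-2-ynamide
Product: 3 (E)-3-(benzyloxy)-N-methoxy-N-methylprop-2-enamide
Conditions: BnOH (1.1 equiv), PMe3 (10 mol %), CH2Cl2, 0 °C → rt, 2 h
Reagents that add atoms: benzyl alcohol, OCc1ccccc1
Why: Phosphine-catalysed oxa-Michael addition of the alcohol to the ynamide should give the thermodynamically preferred (E)-β-alkoxyacrylamide and so introduces the future 5-oxygen as a benzyl ether, distinct from the methyl ethers.

Step 3
Reactants: 3 (E)-3-(benzyloxy)-N-methoxy-N-methylprop-2-enamide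
Product: 5 (Z)-3-(benzyloxy)-2-iodo-N-methoxy-N-methylprop-2-enamide, via acetoxy iodide 4 (not isolated)
Conditions: NIS (1.2 equiv), AcOH (2 equiv), CH2Cl2, rt, dark, 24 h; then Et3N (3 equiv), 0 °C → rt, 12 h
Reagents that add atoms: N-iodosuccinimide, O=C1CCC(=O)N1I
Why: Electrophilic iodination of the push-pull alkene at its nucleophilic α-carbon with acetate capture, followed by base-induced elimination of acetic acid, should give the α-iodo-β-alkoxyacrylamide with iodine and benzyloxy cis.

Step 4
Reactants: 5 (Z)-3-(benzyloxy)-2-iodo-N-methoxy-N-methylprop-2-enamide; 6 dimethyl squarate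
Product: 8 racemic (E)-3-(benzyloxy)-2-(1-hydroxy-2,3-dimethoxy-4-oxocyclobut-2-en-1-yl)-N-methoxy-N-methylprop-2-enamide, via alkenylmagnesium chloride 7 (not isolated)
Conditions: iPrMgCl·LiCl (1.05 equiv), THF, −78 °C, 30 min; cannulate into 6 (1.3 equiv) in THF, −78 → −40 °C, 1 h; sat. aq NH4Cl at −78 °C
Reagents that add atoms: none
Why: Iodine–magnesium exchange on the carbonyl-activated sp2 C–I bond is fast at −78 °C, the cis β-benzyloxy group cannot undergo anti-elimination, and the alkenyl Grignard reagent should add 1,2 to one of the two equivalent strained ketones of the squarate faster than to the Weinreb amide, the carbinol centre being formed racemic and destroyed in step 5.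

Step 5
Reactants: 8 racemic (E)-3-(benzyloxy)-2-(1-hydroxy-2,3-dimethoxy-4-oxocyclobut-2-en-1-yl)-N-methoxy-N-methylprop-2-enamide
Product: 11 2-(benzyloxy)-3,6-dihydroxy-N,4,5-trimethoxy-N-methylbenzamide, via dienylketene 9 (not isolated), via cyclohexadienone 10 (not isolated)
Conditions: degassed toluene (0.02 M), 110 °C, 1–2 h, under Ar
Reagents that add atoms: none
Why: Moore rearrangement: heating opens the cyclobutenone by 4π-conrotatory electrocyclic cleavage of the bond between the carbinol carbon and the ketone, the donor hydroxyl rotating outward and the alkenyl group inward, so that dienylketene 9 has its ketene carbon next to the CH(OBn) terminus. A thermal disrotatory 6π-electrocyclisation then joins these two carbons and closes the six-membered carbocyclic ring A as cyclohexa-2,4-dienone 10, which tautomerises irreversibly to the aromatic hydroquinone 11. The closest known reaction type is the thermal ring expansion of 4-alkenyl- and 4-aryl-4-hydroxycyclobutenones derived from squarate esters to hydroquinones. No stereocentre is created, and the racemic centres of 8 and 10 are lost on aromatisation. The only selectivity needed is the inward rotation of the alkenyl group, which the hydroxyl secures, while the substitution pattern is fixed by connectivity: the ketene carbon becomes C6–OH, the two methoxy-bearing squarate carbons C7 and C8, the carbinol carbon C8a–OH, CH(OBn) becomes C5 and the amide-bearing carbon C4a.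

Step 6
Reactants: 12 2-hydroxy-6-methoxybenzaldehyde
Product: 13 2-(benzyloxy)-6-methoxybenzaldehyde
Conditions: BnBr (1.1 equiv), K2CO3 (1.5 equiv), DMF, 60 °C, 4 h
Reagents that add atoms: benzyl bromide, BrCc1ccccc1
Why: Williamson etherification in DMF should overcome the hydrogen bond of the salicylaldehyde hydroxyl and protects the future 2'-OH against the organolithium chemistry of step 8.

Step 7
Reactants: 13 2-(benzyloxy)-6-methoxybenzaldehyde
Product: 14 1-(benzyloxy)-2-ethynyl-3-methoxybenzene
Conditions: dimethyl (1-diazo-2-oxopropyl)phosphonate (1.3 equiv), K2CO3 (2 equiv), MeOH, 0 °C → rt, 12 h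
Reagents that add atoms: dimethyl (1-diazo-2-oxopropyl)phosphonate, COP(=O)(OC)C(=[N+]=[N-])C(C)=O
Why: The Ohira–Bestmann variant of the Seyferth–Gilbert homologation should convert the aldehyde into the terminal alkyne with one added carbon under mild carbonate conditions that the hindered, electron-rich aldehyde and the benzyl ether tolerate.

Step 8
Reactants: 11 2-(benzyloxy)-3,6-dihydroxy-N,4,5-trimethoxy-N-methylbenzamide; 14 1-(benzyloxy)-2-ethynyl-3-methoxybenzene
Product: 16 1-[2-(benzyloxy)-3,6-dihydroxy-4,5-dimethoxyphenyl]-3-[2-(benzyloxy)-6-methoxyphenyl]prop-2-yn-1-one, via lithium acetylide 15 (not isolated)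
Conditions: 14 (3.3 equiv), n-BuLi (3.2 equiv), THF, −78 °C, 30 min; add 11, −78 → 0 °C, 2 h, under Ar; cold 1 M HCl; excess 14 recovered
Reagents that add atoms: none
Why: Weinreb ketone synthesis, in which two equivalents of acetylide deprotonate the phenols and a third, a slim sp nucleophile, should reach the di-ortho-substituted amide carbonyl to give a chelated tetrahedral adduct that collapses to the ynone only on acidic quench, so that over-addition is excluded.

Step 9
Reactants: 16 1-[2-(benzyloxy)-3,6-dihydroxy-4,5-dimethoxyphenyl]-3-[2-(benzyloxy)-6-methoxyphenyl]prop-2-yn-1-one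
Product: 18 5-(benzyloxy)-2-[2-(benzyloxy)-6-methoxyphenyl]-6-hydroxy-7,8-dimethoxy-4H-chromen-4-one, via enaminone 17 (not isolated)
Conditions: Et2NH (3 equiv), degassed EtOH, 60 °C, 3 h, under Ar
Reagents that add atoms: none
Why: Amine-mediated 6-endo cyclisation: conjugate addition of Et2NH to the ynone gives β-enaminone 17, whose β-carbon is attacked by the only ortho phenol (C8a–OH, since the 5-oxygen is benzylated and the 6-OH cannot reach) in an addition–elimination that expels the amine and closes ring C, which avoids the 5-exo closure to an aurone.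

Step 10
Reactants: 18 5-(benzyloxy)-2-[2-(benzyloxy)-6-methoxyphenyl]-6-hydroxy-7,8-dimethoxy-4H-chromen-4-one
Product: 19 5,6-dihydroxy-2-(2-hydroxy-6-methoxyphenyl)-7,8-dimethoxy-4H-chromen-4-one (5,6,2'-trihydroxy-7,8,6'-trimethoxyflavone)
Conditions: H2 (1 atm), 10% Pd/C, EtOAc–MeOH 1:1, rt, 3 h
Reagents that add atoms: none
Why: Catalytic hydrogenolysis should cleave both aryl benzyl ethers under neutral conditions, while the three methyl ethers and the chromone C2=C3 bond are inert at 1 atm.

## Compound list

1 | propiolic acid | C#CC(=O)O | starting material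
2 | N-methoxy-N-methylprop-2-ynamide | C#CC(=O)N(C)OC | intermediate
3 | (E)-3-(benzyloxy)-N-methoxy-N-methylprop-2-enamide | CON(C)C(=O)/C=C/OCc1ccccc1 | intermediate
4 | 1-(benzyloxy)-2-iodo-3-[methoxy(methyl)amino]-3-oxopropyl acetate, diastereomer mixture, racemic (not isolated) | CC(=O)OC(OCc1ccccc1)C(I)C(=O)N(C)OC | intermediate
5 | (Z)-3-(benzyloxy)-2-iodo-N-methoxy-N-methylprop-2-enamide | CON(C)C(=O)/C(I)=C/OCc1ccccc1 | intermediate
6 | dimethyl squarate (3,4-dimethoxycyclobut-3-ene-1,2-dione) | COC1=C(OC)C(=O)C1=O | starting material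
7 | (Z)-[1-(benzyloxy)-3-[methoxy(methyl)amino]-3-oxoprop-1-en-2-yl]magnesium chloride, LiCl complex (not isolated) | CON(C)C(=O)/C([Mg]Cl)=C/OCc1ccccc1 | intermediate
8 | (E)-3-(benzyloxy)-2-(1-hydroxy-2,3-dimethoxy-4-oxocyclobut-2-en-1-yl)-N-methoxy-N-methylprop-2-enamide, racemic | CON(C)C(=O)/C(=C/OCc1ccccc1)C1(O)C(OC)=C(OC)C1=O | intermediate
9 | (E)-3-(benzyloxy)-2-[(1Z)-1-hydroxy-2,3-dimethoxy-4-oxobuta-1,3-dien-1-yl]-N-methoxy-N-methylprop-2-enamide, dienylketene (not isolated) | O=C=C(OC)/C(OC)=C(O)\C(C(=O)N(C)OC)=C/OCc1ccccc1 | intermediate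
10 | 6-(benzyloxy)-2-hydroxy-N,3,4-trimethoxy-N-methyl-5-oxocyclohexa-1,3-diene-1-carboxamide, racemic (not isolated) | CON(C)C(=O)C1=C(O)C(OC)=C(OC)C(=O)C1OCc1ccccc1 | intermediate
11 | 2-(benzyloxy)-3,6-dihydroxy-N,4,5-trimethoxy-N-methylbenzamide | CON(C)C(=O)c1c(OCc2ccccc2)c(O)c(OC)c(OC)c1O | intermediate
12 | 2-hydroxy-6-methoxybenzaldehyde | COc1cccc(O)c1C=O | starting material
13 | 2-(benzyloxy)-6-methoxybenzaldehyde | COc1cccc(OCc2ccccc2)c1C=O | intermediate
14 | 1-(benzyloxy)-2-ethynyl-3-methoxybenzene | C#Cc1c(OC)cccc1OCc1ccccc1 | intermediate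
15 | lithium [2-(benzyloxy)-6-methoxyphenyl]acetylide (not isolated) | [Li]C#Cc1c(OC)cccc1OCc1ccccc1 | intermediate
16 | 1-[2-(benzyloxy)-3,6-dihydroxy-4,5-dimethoxyphenyl]-3-[2-(benzyloxy)-6-methoxyphenyl]prop-2-yn-1-one | COc1cccc(OCc2ccccc2)c1C#CC(=O)c1c(OCc2ccccc2)c(O)c(OC)c(OC)c1O | intermediate
17 | (E)-1-[2-(benzyloxy)-3,6-dihydroxy-4,5-dimethoxyphenyl]-3-[2-(benzyloxy)-6-methoxyphenyl]-3-(diethylamino)prop-2-en-1-one (not isolated) | CCN(CC)/C(=C/C(=O)c1c(OCc2ccccc2)c(O)c(OC)c(OC)c1O)c1c(OC)cccc1OCc1ccccc1 | intermediate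
18 | 5-(benzyloxy)-2-[2-(benzyloxy)-6-methoxyphenyl]-6-hydroxy-7,8-dimethoxy-4H-chromen-4-one | COc1cccc(OCc2ccccc2)c1-c1cc(=O)c2c(OCc3ccccc3)c(O)c(OC)c(OC)c2o1 | intermediate
19 | 5,6-dihydroxy-2-(2-hydroxy-6-methoxyphenyl)-7,8-dimethoxy-4H-chromen-4-one (5,6,2'-trihydroxy-7,8,6'-trimethoxyflavone) | COc1cccc(O)c1-c1cc(=O)c2c(O)c(O)c(OC)c(OC)c2o1 | target

Total step count: 10. Longest linear sequence: 8 (steps 1–5 and 8–10; steps 6 and 7 make alkyne 14).

Steps most likely to fail:

Step 5. Autoxidation of the very electron-rich hydroquinone during thermolysis and chromatography would erode 11. The fallback sets out from 8 and comes back at 11: the crude thermolysate would be oxidised on purpose with Ag2O in Et2O to the benzoquinone 2-(benzyloxy)-N,4,5-trimethoxy-N-methyl-3,6-dioxocyclohexa-1,4-diene-1-carboxamide F1, which should be stable to chromatography and storage; reduction with aqueous Na2S2O4 in EtOAc directly before step 8 would return 11.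

Step 8. Acyl substitution at a carbonyl flanked by two ortho substituents would be slow in a substrate that is a hydroquinone dianion under the conditions, and electron transfer from that dianion to the ynone being formed could compete. The fallback sets out from 11 and comes back at 16: silylation (TMSCl, Et3N, CH2Cl2) would give 2-(benzyloxy)-N,4,5-trimethoxy-N-methyl-3,6-bis(trimethylsilyloxy)benzamide F2; addition of 15 (1.3 equiv) to this neutral amide would give the ynone 1-[2-(benzyloxy)-4,5-dimethoxy-3,6-bis(trimethylsilyloxy)phenyl]-3-[2-(benzyloxy)-6-methoxyphenyl]prop-2-yn-1-one F3; methanolysis of the silyl ethers (citric acid, MeOH, 0 °C) would return 16.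

Step 4. Consumption of the Weinreb amide by the organomagnesium species, or decay of the β-alkoxyalkenylmagnesium reagent before it meets the squarate, would lower the yield of 8. The fallback sets out from 6 and comes back at 11, carrying an ester, which is more robust towards the magnesium reagent, through the ring construction. Commercial ethyl propiolate and BnOH (PMe3 cat.) would give ethyl (E)-3-(benzyloxy)prop-2-enoate F4; NIS/AcOH then Et3N would give ethyl (Z)-3-(benzyloxy)-2-iodoprop-2-enoate F5; iodine–magnesium exchange (iPrMgCl·LiCl, −78 °C) and addition to 6 would give racemic ethyl (E)-3-(benzyloxy)-2-(1-hydroxy-2,3-dimethoxy-4-oxocyclobut-2-en-1-yl)prop-2-enoate F6; thermolysis as in step 5 would give ethyl 2-(benzyloxy)-3,6-dihydroxy-4,5-dimethoxybenzoate F7; aminolysis with MeNHOMe·HCl and excess iPrMgCl in THF would return 11.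

## Further compounds

F1 | step 5 | 2-(benzyloxy)-N,4,5-trimethoxy-N-methyl-3,6-dioxocyclohexa-1,4-diene-1-carboxamide | CON(C)C(=O)C1=C(OCc2ccccc2)C(=O)C(OC)=C(OC)C1=O
F2 | step 8 | 2-(benzyloxy)-N,4,5-trimethoxy-N-methyl-3,6-bis(trimethylsilyloxy)benzamide | CON(C)C(=O)c1c(OCc2ccccc2)c(O[Si](C)(C)C)c(OC)c(OC)c1O[Si](C)(C)C
F3 | step 8 | 1-[2-(benzyloxy)-4,5-dimethoxy-3,6-bis(trimethylsilyloxy)phenyl]-3-[2-(benzyloxy)-6-methoxyphenyl]prop-2-yn-1-one | COc1cccc(OCc2ccccc2)c1C#CC(=O)c1c(OCc2ccccc2)c(O[Si](C)(C)C)c(OC)c(OC)c1O[Si](C)(C)C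
F4 | step 4 | ethyl (E)-3-(benzyloxy)prop-2-enoate | CCOC(=O)/C=C/OCc1ccccc1
F5 | step 4 | ethyl (Z)-3-(benzyloxy)-2-iodoprop-2-enoate | CCOC(=O)/C(I)=C/OCc1ccccc1
F6 | step 4 | ethyl (E)-3-(benzyloxy)-2-(1-hydroxy-2,3-dimethoxy-4-oxocyclobut-2-en-1-yl)prop-2-enoate, racemic | CCOC(=O)/C(=C/OCc1ccccc1)C1(O)C(OC)=C(OC)C1=O
F7 | step 4 | ethyl 2-(benzyloxy)-3,6-dihydroxy-4,5-dimethoxybenzoate | CCOC(=O)c1c(OCc2ccccc2)c(O)c(OC)c(OC)c1O
A1 | direct plan | 5-(benzyloxy)-2-hydroxy-3,4,6-trimethoxyacetophenone | CC(=O)c1c(O)c(OC)c(OC)c(OCc2ccccc2)c1OC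
A2 | direct plan | 2-(benzyloxy)-6-methoxybenzaldehyde | COc1cccc(OCc2ccccc2)c1C=O
A3 | direct plan | (E)-1-[5-(benzyloxy)-2-hydroxy-3,4,6-trimethoxyphenyl]-3-[2-(benzyloxy)-6-methoxyphenyl]prop-2-en-1-one | COc1cccc(OCc2ccccc2)c1/C=C/C(=O)c1c(O)c(OC)c(OC)c(OCc2ccccc2)c1OC
A4 | direct plan | 6-hydroxy-2-(2-hydroxy-6-methoxyphenyl)-5,7,8-trimethoxy-4H-chromen-4-one | COc1cccc(O)c1-c1cc(=O)c2c(OC)c(O)c(OC)c(OC)c2o1
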